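The readings come from a simulation with constants of no real substance, noise included.

4 questions stand on Sunday's flask, and I answer them with one count: how much target each equivalent of reagent buys.

| flask | substrate | reagent | temperature | remark | time |
|---|---|---|---|---|---|
| Sunday's | 1 M | 1.5 equiv | 90 °C | the very flask that is asked about, followed so far |  |
| Monday's | 1 M | 0.75 equiv | 85 °C | run made earlier |  |
| flask | 1.0 M | 1.50 equiv | 90 °C |  | 5.0 d |

| run | time / h | target / % |
|---|---|---|
| Sunday's | 30.0 | 29 |
| Sunday's | 60.0 | 26 |
| Sunday's | 96.0 | 28 |
| Sunday's | 120 | 25 |
| Monday's | 0.667 | 4 |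
| Monday's | 1.33 | 4 |
| Monday's | 2.00 | 7 |
| Monday's | 2.50 | 10 |

(scatter of a reading: 2 percentage points)

- grey: change nothing and wait 40 h more
- amber: at 5.0 d take out 90% of the target then present, then wait 40 h
- violet: at 5.0 d add reagent, 50.0% of the amount charged, then wait 40 h
- blue: at 5.0 d raise the temperature by 25 K, then wait 40 h

- removed target is counted in
- additions bring no volume worth counting

- target, in percent of the substrate first charged, at 5.0 d
- which option adds most target ("none" when 2 percentage points or less is all one gets) (grey / amber / violet / blue / none)
- target present, with what was taken out counted in, in percent of the substrate first charged, after amber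
- target present, with what was taken out counted in, in percent of the substrate first charged, after violet

Sunday's readings lie flat from 30.0 h to 120 h, and their mean, 27.0%, is my "now". A flat line can mean equilibrium, or it can mean that a sink I cannot see has taken the reagent, and these readings do not tell the two apart. So I write η = 0.180, the reagent yield: target, as a fraction of the substrate charged, per equivalent of reagent charged.

I bracket violet with it. The floor is 27.0%, where the fresh reagent makes no target. For the top of the bracket, which is my estimate and no proof, the added 50.0% of the charge at η gives 14 percentage points. But only 73.0% of the substrate is not yet target, so I scale the gain by that share and reach 36.9%. Amber has the same floor, and it stays there if the sink is the true reading. Violet gains on both readings and amber on one, so I choose violet.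

The forecast says 27%, names amber as best and calls the stop “most simply equilibrium”. Its 35% for violet lies inside my bracket, and its 41% for amber lies above the floor.

The flask gives 25.7% and best violet, which adds 6.8 points and reaches 32.5%. Amber adds 0 points and stays at 25.7%, within the scatter of the floor.

    reagent + loose pair → isomer of the product (k = 73.0 L mol⁻¹ h⁻¹, Ea = 86.0 kJ mol⁻¹)
    2 reagent → homo dimer (k = 0.260 L mol⁻¹ h⁻¹, Ea = 86.0 kJ mol⁻¹)
    tight pair ⇌ loose pair (K = 1.90, k = 18.0 h⁻¹, Ea = 90.0 kJ mol⁻¹, ΔH = −21.0 kJ mol⁻¹)
    reagent + tight pair → target (k = 30.0 L mol⁻¹ h⁻¹, Ea = 63.0 kJ mol⁻¹)
    substrate ⇌ tight pair (K = 0.0140, k = 0.180 h⁻¹, Ea = 107 kJ mol⁻¹, ΔH = −43.0 kJ mol⁻¹)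
    tight pair → side product (k = 0.490 h⁻¹, Ea = 104 kJ mol⁻¹)
    (constants at 90 °C)

Part of the reason shows in the run without the path from 2 reagent to homo dimer, where target reaches 63.7% against 25.7% and violet's gain falls from 6.8 points to 0 points. In this flask the reagent, the limiting reagent here, stands at 0% at 120 h, beside 0.468 M of homo dimer. Counted again, η for this flask is 0.171, while violet's fresh reagent yields 0.0912, less than the 0.180 I carried. The neighbour flask charged with 0.900 equiv gives 20.1%, so its η is 0.223, above the 0.171 of this flask.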